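The readings stem from a simulated flask for substances that don't exist, and the scatter is random.

Late in both earlier runs the starting material is at the noise: by 20.0 min it reads 0.3 % in Sunday's flask and 0 % in Monday's. Yet target stands at 50.3 % and 19.1 % of the charge.

| flask | starting material | partner | free catalyst | remark | time |
|---|---|---|---|---|---|
| Sunday's | 0.15 M | 0.38 M | 10 mM | run made earlier |  |
| Monday's | 0.94 M | 0.38 M | 10 mM | run made earlier |  |
| birch | 0.12 M | 0.380 M | 10 mM |  | 20 min |
| oak | 0.20 M | 0.380 M | 10 mM |  | 20 min |
| cedar | 0.25 M | 0.380 M | 10 mM |  | 20 min |
| elm | 0.40 M | 0.380 M | 10 mM |  | 20 min |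
| alder | 0.60 M | 0.380 M | 10 mM |  | 20 min |

| run | time / min | target / % | starting material / % |
|---|---|---|---|
| Sunday's | 3.00 | 37.5 | 11.6 |
| Sunday's | 6.00 | 48.5 | 2.7 |
| Sunday's | 8.00 | 48.1 | 2.4 |
| Sunday's | 12.0 | 49.7 | 0 |
| Sunday's | 15.0 | 50.0 | 0.1 |
| Sunday's | 20.0 | 50.3 | 0.3 |
| Monday's | 3.00 | 13.9 | 2.6 |
| Monday's | 6.00 | 17.0 | 0.3 |
| Monday's | 8.00 | 17.7 | 1.2 |
| Monday's | 12.0 | 17.7 | 0.3 |
| Monday's | 15.0 | 18.6 | 0.4 |
| Monday's | 20.0 | 19.1 | 0 |

(readings scatter by 1 percentage point)

- the analysis behind the earlier runs scatters by 1 percentage point, standard deviation
- a reading or a percentage of target counts all its forms, free or not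
- "hardly changes" means that all values lie within two and a half points (for a concentration: within two and a half percent of the largest)

- amount of target at the end, in percent of the starting material charged for birch, oak, cedar, elm, alder, in this order
- the course of these numbers from the first flask to the last (rises, then falls / hardly changes / falls all the way / rises all the way / falls, then rises)

1. Monday's last reading comes to 0.180 M of target, less than the 0.38 M of partner charged, so partner does not end it. The rest of the starting material must leave by another way, and the lost share is larger in Monday's flask than in Sunday's. My reckoning takes a main path first order in starting material and a loss second order in it.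

2. At any moment the share going to target is then r/(r + [starting material]), and integrating gives target = r·ln(1 + charge/r).

3. I set r = 0.0600 M, the crossover concentration, the [starting material] at which main path and loss run equally fast. I choose this value to match Sunday's flask: it returns 50.1 % there, where the reading is 50.3 %, so this match is a fit and not a check.

4. First instants: my reckoned share in alder is 9.09 %, and in birch 33.3 %.

5. Middle: as [starting material] falls to r the share climbs to half. Every flask of the row starts above r, so in my reckoning each gains the same 0.0416 M of target below it.

6. End: Sunday's readings of starting material between 3.00 min and 6.00 min give a half-life of about 1.43 min, far shorter than 20 min, so I take the integral as complete in the row. I get 54.9 %, 44.0 %, 39.4 %, 30.6 % and 24.0 %, falling all the way.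

The forecast gives 55 %, 44 %, 39.5 %, 31 % and 24.5 %, falls all the way, from “a side reaction second order in starting material”, and stands up to 0.50 percentage points above my figures.

The flasks give 55.7 %, 44.6 %, 40.0 %, 31.0 % and 24.3 %: falls all the way.

    free catalyst + open intermediate ⇌ catalyst intermediate (K = 89.2 /M, k = 2.38 /M/s)
    partner + catalyst intermediate → free catalyst + target (k = 9.20 /M/s)
    2 starting material → self-condensation product (k = 0.0582 /M/s)
    starting material + free catalyst ⇌ free catalyst + open intermediate (K = 1.10, k = 0.932 /M/s)
    crystals ⇌ target, rate k5*(cs5 - [target]) while solid is left; crystals form when [target] > cs5 (solubility = 0.0530 M, k = 0.591 /s)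

In birch the step from starting material to open intermediate has half of its turnover behind it by 0.972 min and the partner step by 1.81 min, and self-condensation product stands at 44.3 % by 10.0 min. At 20.0 min birch holds 0.017 % of its starting material, the limiting reagent, and 82.4 % of its partner. Monday's flask, charged at 15.7 times r, reckons to 18.0 % and reads 19.1 %. Alder, charged at 10.0 times r, ends with self-condensation product at 75.7 % and target at 24.3 %, crystals 15.4 % among it.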